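**Assumption:** positions are numbered as in the C15 chain of the target (C1≡C2, C3=C4, C6–OAc, C7–O–C12 ring, C13–Br), and both chiral building blocks are taken as catalogue chemicals.

**Retrosynthetic overview**
- Last operations: unmasking of the C≡C–H, and before it closure of the only ring (the oxepene, step 6) at C9=C10 by ring-closing metathesis, with the cis-enyne arm on C7 as the leaving olefin.
- C11–C12: allylsilane addition to an α-bromo oxocarbenium ion (C13–Br directs C12). O7–C12 comes from a 2-bromobutanoate ester via its α-acetoxy ether.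
- C4–C5 and C8–C9 are made together by a two-fold photochemical nickel coupling of a C2-symmetric bis-epoxide with a (Z)-chloroenyne (key step).
- Stereocentres: C6/C7 are bought (L-tartrate-derived bis-epoxide), C13 is bought ((S)-2-bromobutanoic acid, from L-2-aminobutanoic acid), and C12 is induced by C13.

**Step 1**
Reactants: 1 (Z)-1,2-dichloroethene; 2 ethynyl(trimethyl)silane
Product: 3 [(3Z)-4-chlorobut-3-en-1-yn-1-yl]trimethylsilane
Conditions: Pd(PPh3)4 (3 mol%), CuI (6 mol%), n-BuNH2 (2 equiv), 1 (5 equiv), Et2O, 20 °C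
Reagents that add atoms: none
Why: Sonogashira coupling of one vinylic C–Cl bond proceeds with retention of the cis geometry, and the excess of 1 suppresses double coupling.

**Step 2**
Reactants: 3 [(3Z)-4-chlorobut-3-en-1-yn-1-yl]trimethylsilane; 4 (2S,2'S)-2,2'-bioxirane [(2S,3S)-1,2:3,4-diepoxybutane]
Product: 8 (3Z,6S,7S,9Z)-1,12-bis(trimethylsilyl)dodeca-3,9-diene-1,11-diyne-6,7-diol, via iodohydrin 5 (not isolated), via mono-coupled epoxy alcohol 6 (not isolated), via second iodohydrin 7 (not isolated)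
Conditions: 3 (2.4 equiv), NiBr2(dme) (10 mol%), 4,4'-di-tert-butyl-2,2'-bipyridine (12 mol%), [Ir(ppy)2(dtbbpy)]PF6 (1 mol%), NaI (50 mol%), Hantzsch ester (2.4 equiv), 2,6-lutidine (2.4 equiv), DMA, 450 nm LEDs, 20 °C
Reagents that add atoms: none
Why: Proposed new method: a two-fold nickel/photoredox cross-electrophile coupling in which iodide opens each epoxide of 4 at its CH2 terminus to a primary iodohydrin, zerovalent nickel inserts into the activated vinylic C–Cl bond of 3 with retention of the Z geometry, the Hantzsch-ester-fed photoreduced iridium complex keeps nickel low-valent, and iodine-atom abstraction gives a primary β-hydroxyalkyl radical that is captured at the alkenylnickel and reductively eliminated to the C4–C5 and C8–C9 bonds; C6 and C7 are never touched and keep the configuration bought with 4, and the low triplet energy of the iridium sensitiser (about 49 kcal/mol) should leave the Z-enynes unisomerised; closest known reaction type: nickel/photoredox (and nickel/iodide/manganese) cross-electrophile coupling of terminal epoxides with aryl halides.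

**Step 3**
Reactants: 8 (3Z,6S,7S,9Z)-1,12-bis(trimethylsilyl)dodeca-3,9-diene-1,11-diyne-6,7-diol; 9 (2S)-2-bromobutanoic acid
Product: 10 (3Z,6S,7S,9Z)-7-hydroxy-1,12-bis(trimethylsilyl)dodeca-3,9-diene-1,11-diyn-6-yl (2S)-2-bromobutanoate
Conditions: 9 (1.0 equiv), DCC (1.05 equiv), DMAP (5 mol%), CH2Cl2, −20 → 0 °C; recovered 8 recycled
Reagents that add atoms: none
Why: Steglich esterification; because 8 is C2-symmetric, acylation of either hydroxyl (and any later acyl migration) gives the same mono-ester, and C13 enters with the configuration bought in 9.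

**Step 4**
Reactants: 10 (3Z,6S,7S,9Z)-7-hydroxy-1,12-bis(trimethylsilyl)dodeca-3,9-diene-1,11-diyn-6-yl (2S)-2-bromobutanoate
Product: 12 (3Z,6S,7S,9Z)-7-{[(2S)-1-(acetyloxy)-2-bromobutyl]oxy}-1,12-bis(trimethylsilyl)dodeca-3,9-diene-1,11-diyn-6-yl acetate (both epimers at the acetal carbon), via aluminium hemiacetal 11 (not isolated)
Conditions: i-Bu2AlH (2.2 equiv), CH2Cl2, −78 °C; then pyridine, DMAP, Ac2O, −78 → 0 °C
Reagents that add atoms: acetic anhydride CC(=O)OC(C)=O
Why: Rychnovsky reductive acetylation: the ester is reduced only to the aluminium hemiacetal at −78 °C and trapped as the α-acetoxy ether, while the free 6-OH is acetylated in the same operation to install the acetate of the target; the acetal epimers converge in step 5.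

**Step 5**
Reactants: 12 (3Z,6S,7S,9Z)-7-{[(2S)-1-(acetyloxy)-2-bromobutyl]oxy}-1,12-bis(trimethylsilyl)dodeca-3,9-diene-1,11-diyn-6-yl acetate
Product: 13 (3Z,6S,7S,9Z)-7-{[(4R,5S)-5-bromohept-1-en-4-yl]oxy}-1,12-bis(trimethylsilyl)dodeca-3,9-diene-1,11-diyn-6-yl acetate
Conditions: allylSiMe3 (5 equiv), Me3SiOTf (0.5 equiv), CH2Cl2, −78 → −40 °C
Reagents that add atoms: allyltrimethylsilane C=CC[Si](C)(C)C
Why: Ionisation gives the α-bromo oxocarbenium ion and Hosomi–Sakurai allylation occurs anti to the C–Br bond (Cornforth/polar Felkin–Anh 1,2-induction, as for α-halo aldehydes), setting 12R from 13S; the conjugated enyne arms are poor π-nucleophiles, so the Prins cyclisation and 2-oxonia-Cope shift that a plain homoallyl arm would suffer are suppressed.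

**Step 6**
Reactants: 13 (3Z,6S,7S,9Z)-7-{[(4R,5S)-5-bromohept-1-en-4-yl]oxy}-1,12-bis(trimethylsilyl)dodeca-3,9-diene-1,11-diyn-6-yl acetate
Product: 14 (1S,3Z)-1-{(2S,7R)-7-[(1S)-1-bromopropyl]-2,3,6,7-tetrahydrooxepin-2-yl}-6-(trimethylsilyl)hex-3-en-5-yn-1-yl acetate
Conditions: second-generation Grubbs catalyst RuCl2(=CHPh)(H2IMes)(PCy3) (10 mol%), CH2Cl2 (2 mM), 40 °C
Reagents that add atoms: none
Why: Ring-closing metathesis: ruthenium loads on the only terminal olefin and closes the seven-membered ring onto the cis-enyne olefin of the arm on C7 (the arm on C6 could only give an eight-membered ring), expelling the enyne as the ruthenium alkynylcarbene known from enyne cross-metathesis; the ring forces the cis C9=C10 bond and no stereocentre is touched.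

**Step 7**
Reactants: 14 (1S,3Z)-1-{(2S,7R)-7-[(1S)-1-bromopropyl]-2,3,6,7-tetrahydrooxepin-2-yl}-6-(trimethylsilyl)hex-3-en-5-yn-1-yl acetate
Product: 15 (1S,3Z)-1-{(2S,7R)-7-[(1S)-1-bromopropyl]-2,3,6,7-tetrahydrooxepin-2-yl}hex-3-en-5-yn-1-yl acetate
Conditions: Bu4NF (1.2 equiv), AcOH (1.2 equiv), THF, −20 → 0 °C
Reagents that add atoms: none
Why: Buffered fluoride protodesilylation of the alkynylsilane; the acetate, the secondary bromide and the Z-enyne survive these near-neutral conditions.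

**Compound list**
1 | (Z)-1,2-dichloroethene | Cl/C=C\Cl | starting material
2 | ethynyl(trimethyl)silane | C#C[Si](C)(C)C | starting material
3 | [(3Z)-4-chlorobut-3-en-1-yn-1-yl]trimethylsilane | C[Si](C)(C)C#C/C=C\Cl | intermediate
4 | (2S,2'S)-2,2'-bioxirane | C1O[C@@H]1[C@@H]1CO1 | starting material
5 | (1R)-2-iodo-1-[(2S)-oxiran-2-yl]ethan-1-ol (iodohydrin) | IC[C@H](O)[C@@H]1CO1 | intermediate
6 | (1S,3Z)-1-[(2S)-oxiran-2-yl]-6-(trimethylsilyl)hex-3-en-5-yn-1-ol (mono-coupled epoxy alcohol) | C[Si](C)(C)C#C/C=C\C[C@H](O)[C@@H]1CO1 | intermediate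
7 | (2R,3S,5Z)-1-iodo-8-(trimethylsilyl)oct-5-en-7-yne-2,3-diol (second iodohydrin) | C[Si](C)(C)C#C/C=C\C[C@H](O)[C@@H](O)CI | intermediate
8 | (3Z,6S,7S,9Z)-1,12-bis(trimethylsilyl)dodeca-3,9-diene-1,11-diyne-6,7-diol | C[Si](C)(C)C#C/C=C\C[C@H](O)[C@@H](O)C/C=C\C#C[Si](C)(C)C | intermediate
9 | (2S)-2-bromobutanoic acid | CC[C@H](Br)C(O)=O | starting material
10 | (3Z,6S,7S,9Z)-7-hydroxy-1,12-bis(trimethylsilyl)dodeca-3,9-diene-1,11-diyn-6-yl (2S)-2-bromobutanoate | C[Si](C)(C)C#C/C=C\C[C@H](O)[C@@H](OC(=O)[C@@H](Br)CC)C/C=C\C#C[Si](C)(C)C | intermediate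
11 | bis(diisobutylaluminium) derivative of the hemiacetal of 10 (aluminium hemiacetal, acetal carbon unassigned) | C[Si](C)(C)C#C/C=C\C[C@H](O[Al](CC(C)C)CC(C)C)[C@@H](OC(O[Al](CC(C)C)CC(C)C)[C@@H](Br)CC)C/C=C\C#C[Si](C)(C)C | intermediate
12 | (3Z,6S,7S,9Z)-7-{[(2S)-1-(acetyloxy)-2-bromobutyl]oxy}-1,12-bis(trimethylsilyl)dodeca-3,9-diene-1,11-diyn-6-yl acetate (acetal carbon unassigned) | C[Si](C)(C)C#C/C=C\C[C@H](OC(C)=O)[C@@H](OC(OC(C)=O)[C@@H](Br)CC)C/C=C\C#C[Si](C)(C)C | intermediate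
13 | (3Z,6S,7S,9Z)-7-{[(4R,5S)-5-bromohept-1-en-4-yl]oxy}-1,12-bis(trimethylsilyl)dodeca-3,9-diene-1,11-diyn-6-yl acetate | C[Si](C)(C)C#C/C=C\C[C@H](OC(C)=O)[C@@H](O[C@H](CC=C)[C@@H](Br)CC)C/C=C\C#C[Si](C)(C)C | intermediate
14 | (1S,3Z)-1-{(2S,7R)-7-[(1S)-1-bromopropyl]-2,3,6,7-tetrahydrooxepin-2-yl}-6-(trimethylsilyl)hex-3-en-5-yn-1-yl acetate | C[Si](C)(C)C#C/C=C\C[C@H](OC(C)=O)[C@@H]1CC=CC[C@H]([C@@H](Br)CC)O1 | intermediate
15 | (1S,3Z)-1-{(2S,7R)-7-[(1S)-1-bromopropyl]-2,3,6,7-tetrahydrooxepin-2-yl}hex-3-en-5-yn-1-yl acetate | C#C/C=C\C[C@H](OC(C)=O)[C@@H]1CC=CC[C@H]([C@@H](Br)CC)O1 | target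

**Step count and risks**

Total step count: 7. Longest linear sequence: 7 (1 → 3 → 8 → 10 → 12 → 13 → 14 → 15; 6 counted from the bis-epoxide 4).

Steps most likely to fail:

Step 2 (the new coupling). The alkyl radical may add to the enyne instead of being captured at nickel, the Z geometry may leak, and the second coupling may lag behind the first. The fallback uses known chemistry, sets out from 4 and comes back at 8. Compound 4 is opened at both CH2 termini with lithium 4-(trimethylsilyl)buta-1,3-diynide (from 1,4-bis(trimethylsilyl)buta-1,3-diyne and MeLi·LiBr) and BF3·OEt2 in THF at −78 °C to give (6S,7S)-1,12-bis(trimethylsilyl)dodeca-1,3,9,11-tetrayne-6,7-diol F1. Its two internal, non-silylated triple bonds are then reduced cis with zinc activated by Cu(OAc)2 and AgNO3 in MeOH/H2O (or by dialkylborane monohydroboration and protonolysis), which leaves the silyl-capped alkynes alone and gives 8.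

Step 5 (with step 4, the Rychnovsky pair on an α-bromo ester). The deactivated α-bromo α-acetoxy ether may resist clean ionisation, and the C12 ratio rests on acyclic 1,2-induction alone. The fallback sets out from 8 (and 9), comes back at 13, and replaces the ester route by a three-component silyl-modified Sakurai (Markó) coupling. Compound 8 is mono-acetylated (Ac2O 1.0 equiv, pyridine, −20 °C, diol recycled) to (3Z,6S,7S,9Z)-7-hydroxy-1,12-bis(trimethylsilyl)dodeca-3,9-diene-1,11-diyn-6-yl acetate F2. This is silylated in the flask by allylSiMe3 with catalytic Me3SiOTf (propene lost) to its trimethylsilyl ether (3Z,6S,7S,9Z)-1,12-bis(trimethylsilyl)-7-[(trimethylsilyl)oxy]dodeca-3,9-diene-1,11-diyn-6-yl acetate F3. Separately 9 is reduced with BH3·THF to (2S)-2-bromobutan-1-ol F4 and oxidised with Dess–Martin periodinane to (2S)-2-bromobutanal F5, which is used at once as a cold solution. F3, F5 and allylSiMe3 with Me3SiOTf in CH2Cl2 at −78 °C then give 13 through the same oxocarbenium ion, now generated from a silyl hemiacetal.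

Step 6 (metathesis onto a conjugated cis-enyne olefin). Ring closure may be slow, may compete with the eight-membered alternative, or may scramble the remaining Z-enyne. The fallback sets out from 4 (with 3), comes back at 14, and closes the ring between two terminal olefins.
- Under the step 2 conditions with 4 in threefold excess and 3 limiting, the mono-coupled epoxy alcohol 6 is isolated.
- Ac2O/pyridine gives (1S,3Z)-1-[(2S)-oxiran-2-yl]-6-(trimethylsilyl)hex-3-en-5-yn-1-yl acetate F6.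
- LiC≡CH (acetylene, n-BuLi) with BF3·OEt2 in THF at −78 °C opens the epoxide to (3Z,6S,7S)-7-hydroxy-1-(trimethylsilyl)dec-3-ene-1,9-diyn-6-yl acetate F7. The ethynyl group is a masked vinyl group that does not invite Prins or oxonia-Cope chemistry.
- Silylation in the flask gives (3Z,6S,7S)-1-(trimethylsilyl)-7-[(trimethylsilyl)oxy]dec-3-ene-1,9-diyn-6-yl acetate F8, and the silyl-modified Sakurai coupling with F5 and allylSiMe3 (Me3SiOTf, −78 °C) gives (3Z,6S,7S)-7-{[(4R,5S)-5-bromohept-1-en-4-yl]oxy}-1-(trimethylsilyl)dec-3-ene-1,9-diyn-6-yl acetate F9.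
- Semi-hydrogenation of the terminal alkyne only (H2, Pd/CaCO3 poisoned with Pb(OAc)2, quinoline) gives (3Z,6S,7S)-7-{[(4R,5S)-5-bromohept-1-en-4-yl]oxy}-1-(trimethylsilyl)deca-3,9-dien-1-yn-6-yl acetate F10.
- First-generation Grubbs catalyst RuCl2(=CHPh)(PCy3)2 in CH2Cl2 at 40 °C closes the oxepene with loss of ethene to give 14.

**Further compounds**
F1 | step 2 | (6S,7S)-1,12-bis(trimethylsilyl)dodeca-1,3,9,11-tetrayne-6,7-diol | C[Si](C)(C)C#CC#CC[C@H](O)[C@@H](O)CC#CC#C[Si](C)(C)C
F2 | step 5 | (3Z,6S,7S,9Z)-7-hydroxy-1,12-bis(trimethylsilyl)dodeca-3,9-diene-1,11-diyn-6-yl acetate | C[Si](C)(C)C#C/C=C\C[C@H](OC(C)=O)[C@@H](O)C/C=C\C#C[Si](C)(C)C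
F3 | step 5 | (3Z,6S,7S,9Z)-1,12-bis(trimethylsilyl)-7-[(trimethylsilyl)oxy]dodeca-3,9-diene-1,11-diyn-6-yl acetate | C[Si](C)(C)C#C/C=C\C[C@H](OC(C)=O)[C@@H](O[Si](C)(C)C)C/C=C\C#C[Si](C)(C)C
F4 | step 5 | (2S)-2-bromobutan-1-ol | CC[C@H](Br)CO
F5 | step 5 | (2S)-2-bromobutanal | CC[C@H](Br)C=O
F6 | step 6 | (1S,3Z)-1-[(2S)-oxiran-2-yl]-6-(trimethylsilyl)hex-3-en-5-yn-1-yl acetate | C[Si](C)(C)C#C/C=C\C[C@H](OC(C)=O)[C@@H]1CO1
F7 | step 6 | (3Z,6S,7S)-7-hydroxy-1-(trimethylsilyl)dec-3-ene-1,9-diyn-6-yl acetate | C[Si](C)(C)C#C/C=C\C[C@H](OC(C)=O)[C@@H](O)CC#C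
F8 | step 6 | (3Z,6S,7S)-1-(trimethylsilyl)-7-[(trimethylsilyl)oxy]dec-3-ene-1,9-diyn-6-yl acetate | C[Si](C)(C)C#C/C=C\C[C@H](OC(C)=O)[C@@H](O[Si](C)(C)C)CC#C
F9 | step 6 | (3Z,6S,7S)-7-{[(4R,5S)-5-bromohept-1-en-4-yl]oxy}-1-(trimethylsilyl)dec-3-ene-1,9-diyn-6-yl acetate | C[Si](C)(C)C#C/C=C\C[C@H](OC(C)=O)[C@@H](O[C@H](CC=C)[C@@H](Br)CC)CC#C
F10 | step 6 | (3Z,6S,7S)-7-{[(4R,5S)-5-bromohept-1-en-4-yl]oxy}-1-(trimethylsilyl)deca-3,9-dien-1-yn-6-yl acetate | C[Si](C)(C)C#C/C=C\C[C@H](OC(C)=O)[C@@H](O[C@H](CC=C)[C@@H](Br)CC)CC=C
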